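A small charge of starting material, 14 mM, leaks into the open intermediate, and the second intermediate, formed from the partner, captures it. The analysis asks how much open intermediate stands at the end.

| flask | starting material | partner | remark | time |
|---|---|---|---|---|
| east | 14 mM | 51 mM | run made earlier |  |
| south | 14 mM | 110 mM | run made earlier |  |
| autumn | 14 mM | 20.0 mM |  | 2.5 d |
| dawn | 14 mM | 40.0 mM |  | 2.5 d |
| midnight | 14 mM | 80.0 mM |  | 2.5 d |
| summer | 14 mM | 150 mM |  | 2.5 d |

| run | time / h | open intermediate / % | target / % | starting material / % |
|---|---|---|---|---|
| east | 8.00 | 2.7 | 3.4 | 79.7 |
| east | 15.0 | 2.4 | 7.9 | 66.5 |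
| east | 25.0 | 2.5 | 11.3 | 53.4 |
| east | 30.0 | 1.9 | 14.0 | 48.0 |
| east | 40.0 | 1.2 | 17.2 | 40.6 |
| south | 4.00 | 1.2 | 0.7 | 88.2 |
| south | 10.0 | 1.7 | 4.9 | 76.8 |
| south | 20.0 | 1.4 | 10.3 | 59.9 |
| south | 30.0 | 0.8 | 14.4 | 48.8 |
| south | 40.0 | 0.8 | 19.7 | 39.2 |

(each reading ± 0.5 percentage points)

- in percentages every species weighs as the starting material in it: one homo product counts as two
- what was read earlier has a scatter of 0.5 percentage points, one standard deviation
- on the list of suspects stand: starting material -> open intermediate; partner -> second intermediate; open intermediate + second intermediate -> target; 2 open intermediate -> homo product; starting material <-> dormant form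
- "hardly changes" means that all values lie within two and a half points (for a concentration: within two and a half percent of the largest)

- [open intermediate] at the end for autumn, dawn, midnight, summer, in this order
- the course of these numbers from the first flask to the last (rises all the way / hardly changes / rises, then falls / falls all the way / falls, then rises)

1. If a ratio of open intermediate to starting material took no notice of the partner, it would be equal in east and south; that is the zero of the scale. Summed over the readings, it is 0.0371 in east and 0.0189 in south. So it falls as the charge rises to twice that of east.

2. This reckoning therefore treats the capture as pseudo-first-order in open intermediate, with c(second intermediate) taken into its rate constant, and with making and capture in balance. Ratio times charge gives 1.89 mM from east and 2.07 mM from south. These are two runs and two charges, and the gap of 0.180 mM is small for open readings such as 1.4%, each with a scatter of 0.5 percentage points. Their mean, 1.98 mM, is read as the capture ratio: c(open intermediate) · c(second intermediate) / c(starting material).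

3. Carrying the last readings forward to 60 h gives about 27.1% starting material, or 3.80 mM, and about 26.9% target, or 3.77 mM.

4. Two ways now part. With the charge standing in for c(second intermediate), autumn gets 0.376 mM. But each target takes one second intermediate, so charge minus target leaves 16.2 mM and gives 0.464 mM. The charge cheats in autumn, where the target takes 18.9% of it, and hardly in summer, at 2.52%. This reckoning commits to 0.464 mM, 0.208 mM, 0.0988 mM and 0.0515 mM.

5. The forecast, on the grounds that “The ratio open/starting material stays roughly constant in time”, gives 0.35 mM, 0.19 mM, 0.1 mM and 0.053 mM, a course that falls all the way. Its autumn value is lower than the one above.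

    starting material → open intermediate (k = 2.10 × 10⁻⁶ /s)
    partner → second intermediate (k = 8.50 × 10⁻⁵ /s)
    open intermediate + second intermediate → target (k = 0.00130 /M/s)
    2 open intermediate → homo product (k = 4.10 × 10⁻⁵ /M/s)
    starting material ⇌ dormant form (K = 1.70, k = 6.00 × 10⁻⁶ /s)

The flasks give 0.468 mM, 0.202 mM, 0.0935 mM and 0.0482 mM, a course that falls all the way. Autumn holds 17.1 mM of second intermediate at the end, out of a charge of 20.0 mM. The capture ratio, applied to autumn's simulated 4.31 mM of starting material and that second intermediate, gives 0.500 mM of open intermediate. Applied to summer after 25.0 d, with 0.901 mM of starting material and 139 mM of second intermediate, it gives 0.0129 mM, and summer then holds 0.0105 mM.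

(The readings are simulated with constants of no real substance; noise was put on by code.)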